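## Structural features

The target is a trans-2,3-diaryl-2,3-dihydrobenzofuran. Ring A (the benzo ring) is fused to the dihydrofuran ring through C3a and C7a; it carries a free hydroxyl at C6 and, at C5, an (E)-ethenyl bridge to the resorcinol ring E. C2, bonded to the ring oxygen O1, bears the catechol ring D. The neighbouring C3, bonded to C3a, bears the resorcinol ring C; the two contiguous stereocentres are both S and the aryl groups are trans. There are seven free phenols, among them an oxidation-prone catechol, and an electron-rich stilbene that is sensitive to acid, light and oxidants. The C2–O1 bond is a benzylic aryl ether para to a ring D oxygen, so it can ionise towards a quinone methide under acid or base, which would scramble C2 or open the ring. The real difficulty is to set the absolute and relative configuration of C2 and C3 on a scaffold that offers nothing but arenes, and to carry both centres through to the unprotected polyphenol. The key step exploits the fact that C3 is joined to the ring A carbon C3a and stands next to the O-benzylic C2: this is the pattern left when the ring A carbon of a 2-arylchroman-4-one shifts from the carbonyl carbon to the α-carbon, so one stereocentre at C2 of a six-membered precursor can direct the new one at C3.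

## Logic of the disconnections

**21 back to 20 and 19.** The seven phenols are capped: five O–CH3 bonds (rings A, C and E) lead back to 20, and two O–SO2CH3 bonds on ring D lead back to 19. Free phenols would not survive the organometallic and oxidative steps, and the methyl ethers come with the purchased building blocks. The forward demand is a base-induced mesylate cleavage at low temperature that leaves C3–H alone, then a Lewis acid demethylation that neither ionises C2–O1 nor harms the stilbene.

**19 back to 16 and 18.** The C3–ring C bond is cut. C3 is benzylic and flanked by the C2 aryl group, so a C3 radical generated from a carboxyl derivative should be captured trans to ring D, and a carboxyl at C3 is what the ring contraction delivers. Ring C becomes the arylzinc 18, made from 17, and the stereochemical problem shrinks to C2 alone. The forward step must run without an aryl halide in the substrate. 16 is traced through 15 to 14 by changes at the carboxyl group only (O–N and O–CH3 bonds).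

**14 back to 12 and 13.** The C5–vinyl bond is cut. An aryl bromide and a terminal styrene give the (E)-stilbene directly, and a bromide survives the oxidative key step where a stilbene would not. Ring E becomes the purchased alkene 13. The coupling must precede the nickel step and use a base too weak to open the dihydrofuran through the ester enolate.

**12 back to 9.** The C3–C3a bond is cut and the ring A carbon is reattached to the ester carbon, which regenerates a six-membered ketone. This undoes a 1,2-aryl shift and removes one ring bond, the ester and the C3 stereocentre in one move; 9 has a single stereocentre. In the forward direction (through 10 and 11) ring A, and not ring D, must migrate, and C2 must not ionise under acid.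

**9 back to 4 and 8.** The C2–ring D bond is cut. A catalytic enantioselective conjugate addition of an arylboronic acid to a chromone makes this bond and sets C2. Both partners are achiral. The catalyst must control the face of attack, keep the C–Br bond and accept an electron-poor boronic acid.

**4 back to 2 and 1.** The O1–C2 and C2–C3 bonds of the pyranone are cut, removing a one-carbon unit that an amide acetal supplies (through 3). The C–Br bond is cut next. The bromination of 1 must go para to the hydroxyl group.

**8 back to 7, 6 and 5.** The C–B bond is traced to the C–Br bond of 6, and the two O–S bonds to the catechol 5. The mesylates must survive borylation and release of the boronic acid.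

## Other disconnections considered

**Alternative 1:** The cut removes the C2–ring D bond and the C3–C3a bond at once, across what was the alkene of the ring C styrenyl boronate A1. In the forward step, A1 and the ring D aryllithium A2 form a boronate complex, and Pd(OAc)2 with a chiral ferrocene-based bisphosphine of the MandyPhos family and KOTf couples it with the ring A bromide A3. Aryl-palladium activates the alkene, ring D shifts from boron to carbon anti to the metal, and reductive elimination places ring A on the other carbon to give A4.

- In its favour: two C–C bonds and both stereocentres arise in one catalytic enantioselective step from three simple fragments, and ring C is in place from the start.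
- Against it here: a β-aryl alkenyl boronate with an aryl migrating group is at the edge of this coupling, and direct transmetalation (plain Suzuki–Miyaura coupling) would compete. A3 is an electron-rich, ortho-substituted bromide.
- The boron in A4 sits where O1 must end up, but O1 has to come from the ring A oxygen. Ring closure would therefore need net retention at C2, since an invertive displacement would lead to the cis isomer. An acid-mediated closure through the ring D-stabilised cation would be needed, which erases the C2 configuration set by the catalyst and leaves trans selectivity to C3.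
- The ester of A4 still needs reduction, oxidation and olefination to become the stilbene, and ring D is an electron-rich dimethyl ether at the final demethylation.
- Comparison: on structure this alternative is the better one, since it is more convergent and makes the C3 aryl stereocentre directly, without a decarboxylative detour. On mechanism the chosen plan is more predictable, because each stereocentre rests on a well-established reaction type. On step economy the two are about equal.

**Alternative 2:** The cut opens one C–C bond of ring E, between the carbon that bears the vinyl group and its neighbour, and unravels the resorcinol into the styryl triketone A5. In the forward step aqueous KOH makes the terminal methyl carbanion of A5 add to the enone carbonyl; dehydration and enolisation then give the resorcinol A6.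

- In its favour: it mirrors polyketide biosynthesis, needs no metal, keeps the E geometry of the alkene (equal to the chosen plan), and delivers ring E without protecting groups. The last point is better than the chosen plan, which has two more methyl ethers to cleave at the end.
- Against it here: it does not address the core. The (2S,3S)-dihydrobenzofuran must already exist and would still have to be made by another strategy.
- The enone carbonyl of A5 is the least electrophilic of the three and is tied up in enolisation. Oxa-Michael closure of an enol oxygen onto the styryl carbon, pyranone formation and retro-Claisen cleavage would compete in aqueous alkali.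
- A5 itself would need a Heck reaction with an acrylate and then acylation of a diketone dianion on a late intermediate.
- Comparison: on structure it replaces a purchased ring E by a ring that has to be built. On mechanism it trades one reliable palladium coupling for a cyclisation with several competing modes. On step economy it is worse by at least two steps.

**Alternative 3:** The cut removes the C2–C3 and O1–C2 bonds, so the five-membered ring is assembled from a four-atom ring A unit and the one-carbon C2 unit. In the forward step Cs2CO3 turns the ortho-hydroxybenzhydryl sulfone A7 into the ortho-quinone methide A8 and a chiral C2-symmetric thiolanium salt such as A9 into its ylide. The ylide carbon adds to the exocyclic carbon of A8 (the future C3), and the phenoxide then displaces the sulfide at C2 in a 5-exo-tet substitution to give A10.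

- In its favour: it is the most convergent route to the core. Ring C is in place, both stereocentres form in one step, and the anti betaine followed by invertive closure gives the trans ring inherently, which is equal to the chosen plan. A10 carries the same C5 bromide as 12 and could enter the same Heck coupling.
- Against it here: the absolute configuration depends on a stoichiometric chiral sulfide acting through a semi-stabilised benzylic ylide and a planar quinone methide of undefined geometry. This is far less settled than asymmetric variants with acyl- or ester-stabilised ylides, and which antipode of the sulfide leads to the (2S,3S) series would have to be found out.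
- The electron-rich benzylic sulfonium salt is labile, and A8 is stabilised by the para methoxy group and may react sluggishly or dimerise.
- Ring D would be an electron-rich dimethyl ether at the final demethylation, where the C2–O1 bond is most at risk.
- Comparison: on step economy and convergence this alternative is clearly better, with no decarboxylative arylation, no ester handling and roughly half the steps. On mechanism the chosen plan is better for absolute stereocontrol, since it uses a catalytic ligand-controlled addition at one centre and relays it to the second.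

Key step: step 7

Assumption: the facial sense of the Pd/pyridine-oxazoline conjugate addition on chromones is taken to parallel that established for 3-substituted cyclohexenones, which makes (R)-t-BuPyOx the ligand for the (2S)-flavanone 9; if the sense proves opposite, the antipodal ligand is used and nothing else changes.

## Route

Step 1
Reactants: 1 1-(2-hydroxy-4-methoxyphenyl)ethanone
Product: 2 1-(5-bromo-2-hydroxy-4-methoxyphenyl)ethanone
Conditions: NBS, MeCN, 0 °C → rt
Reagents that add atoms: N-bromosuccinimide, O=C1CCC(=O)N1Br
Why: Electrophilic aromatic bromination; C5 is para to the hydroxyl and ortho to the methoxy group, whereas the other activated position, C3, is flanked by both oxygens and hindered.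

Step 2
Reactants: 2 1-(5-bromo-2-hydroxy-4-methoxyphenyl)ethanone
Product: 4 6-bromo-7-methoxy-4H-chromen-4-one, via enaminone 3 (not isolated)
Conditions: Me2NCH(OMe)2, toluene, 100 °C; then conc. HCl, CH2Cl2, 40 °C
Reagents that add atoms: N,N-dimethylformamide dimethyl acetal, COC(OC)N(C)C
Why: Condensation of the methyl ketone with the amide acetal gives the enaminone; under acid the phenol oxygen adds to the β-carbon and dimethylamine is lost, which closes the pyranone (chromone synthesis from an ortho-hydroxyacetophenone).

Step 3
Reactants: 5 4-bromobenzene-1,2-diol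
Product: 6 4-bromo-1,2-phenylene dimethanesulfonate
Conditions: MsCl, Et3N, CH2Cl2, 0 °C
Reagents that add atoms: methanesulfonyl chloride, CS(=O)(=O)Cl
Why: O-Sulfonylation of both phenols; the mesylates protect the catechol and make ring D electron-poor for the key step.

Step 4
Reactants: 6 4-bromo-1,2-phenylene dimethanesulfonate
Product: 7 4-(4,4,5,5-tetramethyl-1,3,2-dioxaborolan-2-yl)-1,2-phenylene dimethanesulfonate
Conditions: B2pin2, Pd(dppf)Cl2, KOAc, 1,4-dioxane, 85 °C
Reagents that add atoms: bis(pinacolato)diboron, CC1(C)OB(OC1(C)C)B1OC(C)(C)C(C)(C)O1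
Why: Miyaura borylation; zerovalent palladium with this ligand inserts into the C–Br bond only, and aryl mesylates are inert to it and to the weak acetate base.

Step 5
Reactants: 7 4-(4,4,5,5-tetramethyl-1,3,2-dioxaborolan-2-yl)-1,2-phenylene dimethanesulfonate
Product: 8 [3,4-bis(methylsulfonyloxy)phenyl]boronic acid
Conditions: NaIO4, NH4OAc, acetone/H2O, rt
Reagents that add atoms: water, O
Why: Periodate cleaves the pinacol released in the hydrolysis equilibrium and so drives the ester to the free boronic acid; the near-neutral medium spares the mesylates.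

Step 6
Reactants: 4 6-bromo-7-methoxy-4H-chromen-4-one; 8 [3,4-bis(methylsulfonyloxy)phenyl]boronic acid
Product: 9 (2S)-6-bromo-7-methoxy-2-[3,4-bis(methylsulfonyloxy)phenyl]chroman-4-one
Conditions: Pd(OCOCF3)2 (5 mol %), (R)-t-BuPyOx (6 mol %), NH4PF6, H2O, ClCH2CH2Cl, 60 °C
Reagents that add atoms: none
Why: Asymmetric conjugate addition of an arylboronic acid to a chromone with cationic divalent palladium and a pyridine-oxazoline ligand: transmetalation, enantio-determining insertion of the C2=C3 bond into the aryl–palladium bond, then protonolysis of the palladium enolate by water. The tert-butyl group of the ligand differentiates the two faces of the enone and sets C2; no zerovalent palladium is formed, so the C–Br bond should survive.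

Step 7
Reactants: 9 (2S)-6-bromo-7-methoxy-2-[3,4-bis(methylsulfonyloxy)phenyl]chroman-4-one
Product: 12 methyl (2S,3S)-5-bromo-6-methoxy-2-[3,4-bis(methylsulfonyloxy)phenyl]-2,3-dihydro-1-benzofuran-3-carboxylate, via methyl enol ether 10 (not isolated), via iodanyl dimethyl ketal 11 (not isolated)
Conditions: PhI(OAc)2 (1.3 equiv), conc. H2SO4, HC(OMe)3, rt → 50 °C
Reagents that add atoms: trimethyl orthoformate, COC(OC)OC
Why: Acid and the orthoformate turn the ketone of 9 into the methyl enol ether 10, whose C3 attacks the trivalent iodine of PhI(OAc)2 on the face away from the C2 aryl group, and methanol traps the oxocarbenium ion as the iodanyl dimethyl ketal 11. The ketal oxygens then push the ring A carbon C4a from C4 onto C3 from the side opposite to the departing iodobenzene; this forms the bond that is C3–C3a of the product, and the dimethoxycarbenium ion left at the former C4 loses a methyl group to give the methyl ester. The closest known reaction type is the oxidative ring contraction of flavanones to methyl trans-2-aryl-2,3-dihydrobenzofuran-3-carboxylates with trivalent iodine reagents or Tl(NO3)3 in trimethyl orthoformate. The dihydrofuran ring is not closed by a cyclisation: it results from contraction of the six-membered pyranone through this 1,2-aryl shift, with O1, C2 and the fused benzene ring carried over intact. The new stereocentre C3 is controlled by C2, since iodination anti to ring D followed by migration with inversion places the ester trans to ring D, which is also the more stable epimer should C3 equilibrate; C2 itself is not touched. The step needs ring A to migrate in preference to a shift of ring D from C2 to C3 (isoflavone) and to plain dehydrogenation (flavone): the 7-methoxy group para to the migrating carbon raises the migratory aptitude of ring A, while the two mesylates make ring D a poor migrating group. The same electron-poor ring D also disfavours acid ionisation of the C2–O1 bond, so the configuration set in step 6 should be kept, and the aryl bromide and the mesylates are inert to the oxidant and to H2SO4.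

Step 8
Reactants: 12 methyl (2S,3S)-5-bromo-6-methoxy-2-[3,4-bis(methylsulfonyloxy)phenyl]-2,3-dihydro-1-benzofuran-3-carboxylate; 13 1-ethenyl-3,5-dimethoxybenzene
Product: 14 methyl (2S,3S)-5-[(E)-2-(3,5-dimethoxyphenyl)ethenyl]-6-methoxy-2-[3,4-bis(methylsulfonyloxy)phenyl]-2,3-dihydro-1-benzofuran-3-carboxylate
Conditions: Pd2(dba)3, [HP(t-Bu)3]BF4, Cy2NMe, 1,4-dioxane, 80 °C
Reagents that add atoms: none
Why: Mizoroki–Heck reaction: zerovalent palladium inserts into the C5–Br bond, syn addition to the unsubstituted alkene carbon and syn β-hydride elimination give the (E)-stilbene. The bulky trialkylphosphine activates the electron-rich bromide but not aryl mesylates, and the hindered amine is too weak a base to open the dihydrofuran through the ester enolate.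

Step 9
Reactants: 14 methyl (2S,3S)-5-[(E)-2-(3,5-dimethoxyphenyl)ethenyl]-6-methoxy-2-[3,4-bis(methylsulfonyloxy)phenyl]-2,3-dihydro-1-benzofuran-3-carboxylate
Product: 15 (2S,3S)-5-[(E)-2-(3,5-dimethoxyphenyl)ethenyl]-6-methoxy-2-[3,4-bis(methylsulfonyloxy)phenyl]-2,3-dihydro-1-benzofuran-3-carboxylic acid
Conditions: Me3SnOH, ClCH2CH2Cl, 80 °C; then aq. HCl
Reagents that add atoms: trimethyltin hydroxide, C[Sn](C)(C)O
Why: Methyl ester cleavage with trimethyltin hydroxide: the tin centre activates the ester carbonyl and delivers hydroxide under nearly neutral conditions, so the aryl mesylates should not be saponified and no ester enolate is formed. Any epimerisation at C3 would be of no consequence, because C3 becomes a radical in step 11.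

Step 10
Reactants: 15 (2S,3S)-5-[(E)-2-(3,5-dimethoxyphenyl)ethenyl]-6-methoxy-2-[3,4-bis(methylsulfonyloxy)phenyl]-2,3-dihydro-1-benzofuran-3-carboxylic acid
Product: 16 1,3-dioxoisoindolin-2-yl (2S,3S)-5-[(E)-2-(3,5-dimethoxyphenyl)ethenyl]-6-methoxy-2-[3,4-bis(methylsulfonyloxy)phenyl]-2,3-dihydro-1-benzofuran-3-carboxylate
Conditions: N-hydroxyphthalimide, i-PrN=C=N-i-Pr, DMAP (cat.), CH2Cl2, rt
Reagents that add atoms: N-hydroxyphthalimide, O=C1c2ccccc2C(=O)N1O
Why: Steglich-type esterification through the O-acylisourea gives the N-acyloxyphthalimide, a redox-active ester that accepts one electron and loses CO2.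

Step 11
Reactants: 16 1,3-dioxoisoindolin-2-yl (2S,3S)-5-[(E)-2-(3,5-dimethoxyphenyl)ethenyl]-6-methoxy-2-[3,4-bis(methylsulfonyloxy)phenyl]-2,3-dihydro-1-benzofuran-3-carboxylate; 17 1-bromo-3,5-dimethoxybenzene
Product: 19 4-[(2S,3S)-3-(3,5-dimethoxyphenyl)-5-[(E)-2-(3,5-dimethoxyphenyl)ethenyl]-6-methoxy-2,3-dihydro-1-benzofuran-2-yl]-1,2-phenylene dimethanesulfonate, via (3,5-dimethoxyphenyl)zinc chloride 18 (not isolated)
Conditions: 17, Mg, LiCl, THF, rt, then ZnCl2; added to 16, NiCl2·glyme (20 mol %), 4,4'-di-tert-butyl-2,2'-bipyridine (40 mol %), THF/DMF, rt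
Reagents that add atoms: none
Why: Decarboxylative Negishi-type arylation of a secondary redox-active ester: low-valent nickel reduces the N-acyloxyphthalimide, CO2 and phthalimide are lost, and the benzylic C3 radical is captured by aryl-nickel, which forms the C3–ring C bond by reductive elimination. The planar radical is approached on the face away from ring D at C2, so ring C should arrive trans, which is also the more stable arrangement; the C5–Br bond was used up in step 8, so no aryl halide competes for nickel.

Step 12
Reactants: 19 4-[(2S,3S)-3-(3,5-dimethoxyphenyl)-5-[(E)-2-(3,5-dimethoxyphenyl)ethenyl]-6-methoxy-2,3-dihydro-1-benzofuran-2-yl]-1,2-phenylene dimethanesulfonate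
Product: 20 4-[(2S,3S)-3-(3,5-dimethoxyphenyl)-5-[(E)-2-(3,5-dimethoxyphenyl)ethenyl]-6-methoxy-2,3-dihydro-1-benzofuran-2-yl]benzene-1,2-diol
Conditions: LiN(i-Pr)2 (5 equiv), THF, −78 → 0 °C; then aq. NH4Cl
Reagents that add atoms: none
Why: Base-induced cleavage of aryl mesylates: the amide removes a proton from each S-methyl group and the carbanion expels the aryloxide as sulfene (E1cB), which the amide traps. At low temperature the far less acidic C3–H and the methyl ethers should not react, and the substrate has no free phenol at this stage.

Step 13
Reactants: 20 4-[(2S,3S)-3-(3,5-dimethoxyphenyl)-5-[(E)-2-(3,5-dimethoxyphenyl)ethenyl]-6-methoxy-2,3-dihydro-1-benzofuran-2-yl]benzene-1,2-diol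
Product: 21 5-[(E)-2-[(2S,3S)-2-(3,4-dihydroxyphenyl)-3-(3,5-dihydroxyphenyl)-6-hydroxy-2,3-dihydro-1-benzofuran-5-yl]ethenyl]benzene-1,3-diol
Conditions: BBr3 (excess), CH2Cl2, −78 → 0 °C; then H2O
Reagents that add atoms: none
Why: Lewis acid cleavage of aryl methyl ethers: BBr3 binds each methoxy oxygen and bromide removes the methyl group by SN2, and hydrolysis frees the phenols. The catechol is first tied up as a cyclic bromoborate, which tempers the donor strength of ring D towards C2–O1, and the low temperature should preserve the stilbene and the trans stereocentres.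

## Compound list

1 | 1-(2-hydroxy-4-methoxyphenyl)ethanone | CC(=O)c1ccc(OC)cc1O | starting material
2 | 1-(5-bromo-2-hydroxy-4-methoxyphenyl)ethanone | CC(=O)c1cc(Br)c(OC)cc1O | intermediate
3 | (E)-1-(5-bromo-2-hydroxy-4-methoxyphenyl)-3-(dimethylamino)prop-2-en-1-one | CN(C)/C=C/C(=O)c1cc(Br)c(OC)cc1O | intermediate
4 | 6-bromo-7-methoxy-4H-chromen-4-one | O=c1ccoc2cc(OC)c(Br)cc12 | intermediate
5 | 4-bromobenzene-1,2-diol | Oc1ccc(Br)cc1O | starting material
6 | 4-bromo-1,2-phenylene dimethanesulfonate | CS(=O)(=O)Oc1ccc(Br)cc1OS(C)(=O)=O | intermediate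
7 | 4-(4,4,5,5-tetramethyl-1,3,2-dioxaborolan-2-yl)-1,2-phenylene dimethanesulfonate | CS(=O)(=O)Oc1ccc(B2OC(C)(C)C(C)(C)O2)cc1OS(C)(=O)=O | intermediate
8 | [3,4-bis(methylsulfonyloxy)phenyl]boronic acid | CS(=O)(=O)Oc1ccc(B(O)O)cc1OS(C)(=O)=O | intermediate
9 | (2S)-6-bromo-7-methoxy-2-[3,4-bis(methylsulfonyloxy)phenyl]chroman-4-one | Brc2cc3c(cc2OC)O[C@H](c2ccc(OS(C)(=O)=O)c(OS(C)(=O)=O)c2)CC3=O | intermediate
10 | (2S)-6-bromo-4,7-dimethoxy-2-[3,4-bis(methylsulfonyloxy)phenyl]-2H-chromene | Brc2cc3c(cc2OC)O[C@H](c2ccc(OS(C)(=O)=O)c(OS(C)(=O)=O)c2)C=C3OC | intermediate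
11 | (2R,3R)-3-[acetoxy(phenyl)-λ3-iodanyl]-6-bromo-4,4,7-trimethoxy-2-[3,4-bis(methylsulfonyloxy)phenyl]chromane (iodine trans to ring D; acetate drawn as the second ligand on iodine; the C2 descriptor differs from 9 only through the priority of C3) | Brc2cc3c(cc2OC)O[C@H](c2ccc(OS(C)(=O)=O)c(OS(C)(=O)=O)c2)[C@@H](I(OC(C)=O)c2ccccc2)C3(OC)OC | intermediate
12 | methyl (2S,3S)-5-bromo-6-methoxy-2-[3,4-bis(methylsulfonyloxy)phenyl]-2,3-dihydro-1-benzofuran-3-carboxylate | Brc2cc3c(cc2OC)O[C@H](c2ccc(OS(C)(=O)=O)c(OS(C)(=O)=O)c2)[C@H]3C(=O)OC | intermediate
13 | 1-ethenyl-3,5-dimethoxybenzene (3,5-dimethoxystyrene) | COc1cc(C=C)cc(OC)c1 | starting material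
14 | methyl (2S,3S)-5-[(E)-2-(3,5-dimethoxyphenyl)ethenyl]-6-methoxy-2-[3,4-bis(methylsulfonyloxy)phenyl]-2,3-dihydro-1-benzofuran-3-carboxylate | COc1cc(/C=C/c2cc3c(cc2OC)O[C@H](c2ccc(OS(C)(=O)=O)c(OS(C)(=O)=O)c2)[C@H]3C(=O)OC)cc(OC)c1 | intermediate
15 | (2S,3S)-5-[(E)-2-(3,5-dimethoxyphenyl)ethenyl]-6-methoxy-2-[3,4-bis(methylsulfonyloxy)phenyl]-2,3-dihydro-1-benzofuran-3-carboxylic acid | COc1cc(/C=C/c2cc3c(cc2OC)O[C@H](c2ccc(OS(C)(=O)=O)c(OS(C)(=O)=O)c2)[C@H]3C(=O)O)cc(OC)c1 | intermediate
16 | 1,3-dioxoisoindolin-2-yl (2S,3S)-5-[(E)-2-(3,5-dimethoxyphenyl)ethenyl]-6-methoxy-2-[3,4-bis(methylsulfonyloxy)phenyl]-2,3-dihydro-1-benzofuran-3-carboxylate | COc1cc(/C=C/c2cc3c(cc2OC)O[C@H](c2ccc(OS(C)(=O)=O)c(OS(C)(=O)=O)c2)[C@H]3C(=O)ON2C(=O)c4ccccc4C2=O)cc(OC)c1 | intermediate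
17 | 1-bromo-3,5-dimethoxybenzene | COc1cc(Br)cc(OC)c1 | starting material
18 | (3,5-dimethoxyphenyl)zinc chloride (as its LiCl complex in THF) | COc1cc([Zn]Cl)cc(OC)c1 | intermediate
19 | 4-[(2S,3S)-3-(3,5-dimethoxyphenyl)-5-[(E)-2-(3,5-dimethoxyphenyl)ethenyl]-6-methoxy-2,3-dihydro-1-benzofuran-2-yl]-1,2-phenylene dimethanesulfonate | COc1cc(/C=C/c2cc3c(cc2OC)O[C@H](c2ccc(OS(C)(=O)=O)c(OS(C)(=O)=O)c2)[C@H]3c2cc(OC)cc(OC)c2)cc(OC)c1 | intermediate
20 | 4-[(2S,3S)-3-(3,5-dimethoxyphenyl)-5-[(E)-2-(3,5-dimethoxyphenyl)ethenyl]-6-methoxy-2,3-dihydro-1-benzofuran-2-yl]benzene-1,2-diol | COc1cc(/C=C/c2cc3c(cc2OC)O[C@H](c2ccc(O)c(O)c2)[C@H]3c2cc(OC)cc(OC)c2)cc(OC)c1 | intermediate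
21 | 5-[(E)-2-[(2S,3S)-2-(3,4-dihydroxyphenyl)-3-(3,5-dihydroxyphenyl)-6-hydroxy-2,3-dihydro-1-benzofuran-5-yl]ethenyl]benzene-1,3-diol | Oc1cc(O)cc(/C=C/c2cc3c(cc2O)O[C@H](c2ccc(O)c(O)c2)[C@H]3c2cc(O)cc(O)c2)c1 | target

## Step count and least certain steps

Total: 13 steps. Longest linear sequence: 11 steps (5 → 6 → 7 → 8 → 9 → 12 → 14 → 15 → 16 → 19 → 20 → 21); the ring A branch (1 → 2 → 4) joins at step 6.

**Step 7 (key step).** The most likely failures are a diversion of the iodanyl intermediate into dehydrogenation (flavone) or into a shift of ring D, and slow migration of ring A because the bromine meta to the migrating carbon lowers its donor strength. Partial loss of configuration at C2 through acid-induced ring opening is a lesser risk.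

Fallback: a Wolff ring contraction, which moves the same ring A carbon to C3. It sets out from 9 and comes back at 12.
- 9 would be activated with LiN(SiMe3)2 and CF3CO2CH2CF3 in THF at −78 °C to give (2S)-6-bromo-7-methoxy-2-[3,4-bis(methylsulfonyloxy)phenyl]-3-(trifluoroacetyl)chroman-4-one F1.
- Deacylative diazo transfer with 4-acetamidobenzenesulfonyl azide, Et3N and water in MeCN would give the diazoketone (2R)-6-bromo-3-diazo-7-methoxy-2-[3,4-bis(methylsulfonyloxy)phenyl]chroman-4-one F2. The arrangement at C2 is that of 9; only the descriptor changes.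
- Irradiation in methanol would trigger the Wolff rearrangement. The cyclic diazoketone is locked s-cis, the ring A carbon shifts from the carbonyl carbon to C3, and methanol adds to the ketene.
- The kinetic protonation may favour the cis ester methyl (2S,3R)-5-bromo-6-methoxy-2-[3,4-bis(methylsulfonyloxy)phenyl]-2,3-dihydro-1-benzofuran-3-carboxylate F3, which DBU would equilibrate to the trans ester 12.

**Step 6.** Transmetalation of the electron-poor boronic acid may be slow and lose out to protodeboronation, the 7-methoxychromone is a weak acceptor, and facial discrimination may be insufficient.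

Fallback: build the flavanone by a chalcone route and resolve it. It sets out from 2 and comes back at 9.
- 2 would be condensed under acid (BF3·OEt2, dioxane; Claisen–Schmidt type) with 4-formyl-1,2-phenylene dimethanesulfonate F4, made from commercial 3,4-dihydroxybenzaldehyde with MsCl and Et3N. This would give the chalcone (E)-1-(5-bromo-2-hydroxy-4-methoxyphenyl)-3-[3,4-bis(methylsulfonyloxy)phenyl]prop-2-en-1-one F5.
- NaOAc in refluxing ethanol would close F5 by oxa-Michael addition to the racemic flavanone 6-bromo-7-methoxy-2-[3,4-bis(methylsulfonyloxy)phenyl]chroman-4-one F6.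
- Preparative chromatography on a chiral stationary phase would deliver 9. The unwanted antipode would be racemised through ring opening with NaOAc and recycled.

**Step 11.** The benzylic C3 radical may be lost to dimerisation or hydrogen abstraction before nickel captures it, zerovalent nickel may insert into the aryl mesylate C–O bonds, and the alkylnickel intermediate may eliminate the β-aryloxy group and open the ring.

Fallback: change the order and the metal, so that the radical step runs on a substrate without the stilbene and with a catalyst that does not touch aryl sulfonates or the aryl bromide. It sets out from 12 and comes back at 19.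
- Me3SnOH would give (2S,3S)-5-bromo-6-methoxy-2-[3,4-bis(methylsulfonyloxy)phenyl]-2,3-dihydro-1-benzofuran-3-carboxylic acid F7.
- N-Hydroxyphthalimide and the carbodiimide would give 1,3-dioxoisoindolin-2-yl (2S,3S)-5-bromo-6-methoxy-2-[3,4-bis(methylsulfonyloxy)phenyl]-2,3-dihydro-1-benzofuran-3-carboxylate F8.
- Iron-catalysed decarboxylative arylation with 18 (Fe(acac)3, 1,2-bis(diphenylphosphino)benzene, THF) would give 4-[(2S,3S)-5-bromo-3-(3,5-dimethoxyphenyl)-6-methoxy-2,3-dihydro-1-benzofuran-2-yl]-1,2-phenylene dimethanesulfonate F9.
- The Heck coupling with 13 under the conditions of step 8 would then give 19.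

**Step 13.** Once ring D has become a donor, the Lewis acid may ionise the C2–O1 bond, and the hydrogen bromide released from the free catechol may add to the electron-rich stilbene. Either would erode the trans-dihydrofuran or the alkene.

Fallback: invert the order of the two deprotections. It sets out from 19 and comes back at 21.
- BBr3 in CH2Cl2 would be applied to 19 first. Ring D is then still electron-poor, and the medium stays free of hydrogen bromide until the quench because no free hydroxyl is present. This would give 4-[(2S,3S)-3-(3,5-dihydroxyphenyl)-5-[(E)-2-(3,5-dihydroxyphenyl)ethenyl]-6-hydroxy-2,3-dihydro-1-benzofuran-2-yl]-1,2-phenylene dimethanesulfonate F10.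
- Degassed aqueous KOH in methanol under argon would then cleave the two mesylates, and acidification would give 21.

## Further compounds

F1 | step 7 | (2S)-6-bromo-7-methoxy-2-[3,4-bis(methylsulfonyloxy)phenyl]-3-(trifluoroacetyl)chroman-4-one (C3 epimers or enol) | Brc2cc3c(cc2OC)O[C@H](c2ccc(OS(C)(=O)=O)c(OS(C)(=O)=O)c2)C(C(=O)C(F)(F)F)C3=O
F2 | step 7 | (2R)-6-bromo-3-diazo-7-methoxy-2-[3,4-bis(methylsulfonyloxy)phenyl]chroman-4-one | Brc2cc3c(cc2OC)O[C@H](c2ccc(OS(C)(=O)=O)c(OS(C)(=O)=O)c2)C(=[N+]=[N-])C3=O
F3 | step 7 | methyl (2S,3R)-5-bromo-6-methoxy-2-[3,4-bis(methylsulfonyloxy)phenyl]-2,3-dihydro-1-benzofuran-3-carboxylate | Brc2cc3c(cc2OC)O[C@H](c2ccc(OS(C)(=O)=O)c(OS(C)(=O)=O)c2)[C@@H]3C(=O)OC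
F4 | step 6 | 4-formyl-1,2-phenylene dimethanesulfonate | O=Cc1ccc(OS(C)(=O)=O)c(OS(C)(=O)=O)c1
F5 | step 6 | (E)-1-(5-bromo-2-hydroxy-4-methoxyphenyl)-3-[3,4-bis(methylsulfonyloxy)phenyl]prop-2-en-1-one | COc1cc(O)c(cc1Br)C(=O)/C=C/c1ccc(OS(C)(=O)=O)c(OS(C)(=O)=O)c1
F6 | step 6 | racemic 6-bromo-7-methoxy-2-[3,4-bis(methylsulfonyloxy)phenyl]chroman-4-one | Brc1cc2c(cc1OC)OC(c1ccc(OS(C)(=O)=O)c(OS(C)(=O)=O)c1)CC2=O
F7 | step 11 | (2S,3S)-5-bromo-6-methoxy-2-[3,4-bis(methylsulfonyloxy)phenyl]-2,3-dihydro-1-benzofuran-3-carboxylic acid | Brc2cc3c(cc2OC)O[C@H](c2ccc(OS(C)(=O)=O)c(OS(C)(=O)=O)c2)[C@H]3C(=O)O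
F8 | step 11 | 1,3-dioxoisoindolin-2-yl (2S,3S)-5-bromo-6-methoxy-2-[3,4-bis(methylsulfonyloxy)phenyl]-2,3-dihydro-1-benzofuran-3-carboxylate | Brc2cc3c(cc2OC)O[C@H](c2ccc(OS(C)(=O)=O)c(OS(C)(=O)=O)c2)[C@H]3C(=O)ON2C(=O)c4ccccc4C2=O
F9 | step 11 | 4-[(2S,3S)-5-bromo-3-(3,5-dimethoxyphenyl)-6-methoxy-2,3-dihydro-1-benzofuran-2-yl]-1,2-phenylene dimethanesulfonate | Brc2cc3c(cc2OC)O[C@H](c2ccc(OS(C)(=O)=O)c(OS(C)(=O)=O)c2)[C@H]3c2cc(OC)cc(OC)c2
F10 | step 13 | 4-[(2S,3S)-3-(3,5-dihydroxyphenyl)-5-[(E)-2-(3,5-dihydroxyphenyl)ethenyl]-6-hydroxy-2,3-dihydro-1-benzofuran-2-yl]-1,2-phenylene dimethanesulfonate | Oc1cc(O)cc(/C=C/c2cc3c(cc2O)O[C@H](c2ccc(OS(C)(=O)=O)c(OS(C)(=O)=O)c2)[C@H]3c2cc(O)cc(O)c2)c1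
A1 | alternative 1 | 2-[(E)-2-(3,5-dimethoxyphenyl)ethenyl]-4,4,5,5-tetramethyl-1,3,2-dioxaborolane | COc1cc(/C=C/B2OC(C)(C)C(C)(C)O2)cc(OC)c1
A2 | alternative 1 | (3,4-dimethoxyphenyl)lithium | [Li]c1ccc(OC)c(OC)c1
A3 | alternative 1 | methyl 5-bromo-2-methoxy-4-(methoxymethoxy)benzoate | COC(=O)c1cc(Br)c(OCOC)cc1OC
A4 | alternative 1 | methyl 5-[(1S,2S)-2-(3,4-dimethoxyphenyl)-1-(3,5-dimethoxyphenyl)-2-(4,4,5,5-tetramethyl-1,3,2-dioxaborolan-2-yl)ethyl]-2-methoxy-4-(methoxymethoxy)benzoate | CC1(C)OB(OC1(C)C)[C@H](c1ccc(OC)c(OC)c1)[C@H](c1cc(C(=O)OC)c(OC)cc1OCOC)c1cc(OC)cc(OC)c1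
A5 | alternative 2 | (1E)-1-[(2S,3S)-2-(3,4-dimethoxyphenyl)-3-(3,5-dimethoxyphenyl)-6-methoxy-2,3-dihydro-1-benzofuran-5-yl]oct-1-ene-3,5,7-trione | CC(=O)CC(=O)CC(=O)/C=C/c1cc2c(cc1OC)O[C@H](c1ccc(OC)c(OC)c1)[C@H]2c1cc(OC)cc(OC)c1
A6 | alternative 2 | 5-{(E)-2-[(2S,3S)-2-(3,4-dimethoxyphenyl)-3-(3,5-dimethoxyphenyl)-6-methoxy-2,3-dihydro-1-benzofuran-5-yl]ethenyl}benzene-1,3-diol | Oc1cc(O)cc(/C=C/c2cc3c(cc2OC)O[C@H](c2ccc(OC)c(OC)c2)[C@H]3c2cc(OC)cc(OC)c2)c1
A7 | alternative 3 | 4-bromo-2-[(3,5-dimethoxyphenyl)(4-methylbenzenesulfonyl)methyl]-5-methoxyphenol | Cc1ccc(cc1)S(=O)(=O)C(c1cc(OC)cc(OC)c1)c1cc(Br)c(OC)cc1O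
A8 | alternative 3 | 4-bromo-6-[(3,5-dimethoxyphenyl)methylidene]-3-methoxycyclohexa-2,4-dien-1-one | O=C1C=C(OC)C(Br)=CC1=Cc1cc(OC)cc(OC)c1
A9 | alternative 3 | trans-1-[(3,4-dimethoxyphenyl)methyl]-2,5-dimethylthiolan-1-ium trifluoromethanesulfonate (the enantiomer that gives A10, drawn without its configuration) | CC1CCC(C)[S+]1Cc1ccc(OC)c(OC)c1.[O-]S(=O)(=O)C(F)(F)F
A10 | alternative 3 | (2S,3S)-5-bromo-2-(3,4-dimethoxyphenyl)-3-(3,5-dimethoxyphenyl)-6-methoxy-2,3-dihydro-1-benzofuran | Brc2cc3c(cc2OC)O[C@H](c2ccc(OC)c(OC)c2)[C@H]3c2cc(OC)cc(OC)c2
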